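## Structural features

Target 22 contains three rings: benzene ring A (C1'–C6'), the 2,2-dimethyl-2H-pyran ring B fused to it through the oxygen on C2' and the carbon C3' (together a 2,2-dimethylchromene), and cyclohexene ring C (C1–C6, alkene C3=C4, methyl on C3). Rings A and C are not fused: they are joined only through ketone carbon C7, which sits on C1' between the pyran oxygen (C2') and the free phenol (C6'), para to the methoxy group (C4'), and on C1 of ring C. Ring C carries three contiguous stereocentres, C6 (phenyl), C1 (acyl) and C2 (prenyl), configured 1R,2S,6R: acyl trans to phenyl and cis to prenyl, prenyl and phenyl trans across C1. C1 is α to the carbonyl and can be set by protonation, but C2 and C6 cannot be corrected, so the real difficulty is to fix C6 in absolute terms and then to place hydrogen at C2 on the phenyl face while the alkene ends at C3=C4 and not at C2=C3. The fragile features are the two trisubstituted alkenes (prenyl and C3=C4) and the chromene C=C, which are sensitive to acid and electrophiles, the hindered chelated ortho-hydroxyaryl ketone, and the enolisable C1 centre. The key step exploits the fact that C7–C1, C2(prenyl)=C3(methyl) and C4 map onto the carboxyl carbon and C3–C6 of a 2-pyrone-3-carboxylate, while C5–C6(phenyl) is styrene: one [4+2] addition forms C4–C5 and C1–C6 and leaves a lactone oxygen on C4 that later directs a hydride to C2. Of the two carboxyl carbons that this diene places on C1, it is the ester carbon that survives as C7; the bridging lactone carbonyl serves as the stereochemical relay and then leaves as CO2.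

## Logic of the disconnections

22 ⇒ 20 + 21. The O–C(Me2) bond and the C3'–CH bond of ring B are cut. Ring B is the formal condensation product of an ortho C–H/O–H pair of a phenol with a five-carbon enal, and removing it leaves a ring A whose two positions ortho to C7 are equivalent, so no regiochemical question arises. The forward step must stop after one annulation and must not disturb C1.

20 ⇒ 19 ⇒ 18 ⇒ 14 + 17, with 17 ⇐ 16 ⇐ 15. The C7–C1' bond is cut. C1' lies between two oxygens, the natural site for lithiation once both are acetal-protected, and C7 as an aldehyde is the electrophile most likely to accept so hindered a nucleophile. This divides the molecule into ring C with all its stereocentres (14) and a symmetrical arene. The forward steps need addition faster than enolisation of 14, and an oxidation and an acetal cleavage that spare three alkenes.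

14 ⇒ 13 ⇒ 12. No skeletal bond is cut; C7 is taken back to the ester oxidation level, in which it is carried through the ring-forming chemistry. The only demand is that C1 is not epimerised.

12 ⇒ 11 ⇒ 10. Here bonds are restored, not cut: the C4–O bond and the one-carbon bridge from that oxygen to C1, with the alkene moved back from C3=C4 to C2=C3. The reason is that 10 holds in one rigid frame the information for C2 (through the face of the C4–O bond), for C6 and for the alkene position. The forward step needs ionisation with inversion at C4, hydride delivery to the more substituted allyl terminus C2, loss of CO2 from C1, and protonation of C1 anti to the C2 side chain.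

10 ⇒ 8 + 9. C1–C6 and C4–C5 are cut in a retro-[4+2] sense. Three stereocentres and ring C are traded for a flat, achiral heteroaromatic diene and a commodity alkene. The forward step must control regiochemistry (benzylic carbon to C1), endo orientation and the face of 8, at a temperature below that of CO2 extrusion.

8 ⇒ 6 + 7. The bond between C2 and the side-chain CH2 is cut. C2 is the β-carbon of a vinylogous carbonate, so an enol sulfonate there is an excellent cross-coupling electrophile, and the side chain arrives as an intact five-carbon unit. The allyl unit must be delivered through its unsubstituted terminus under non-basic conditions.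

6 ⇒ 5 ⇒ 4. The sulfonate is returned to the enol, and the lactone C–O bond (ring oxygen to the carbonyl that is later lost) is cut; the ring oxygen is traced to a masked aldehyde at C4. This gives an open chain that holds every carbon of the diene. Lactonisation must be faster than cleavage of the tricarbonyl.

4 ⇒ 1 + 3, with 3 ⇐ 2. The C1–C2 bond is cut: C1 with both its carboxyl carbons is 1, and C2–C3(methyl)–C4 is a three-carbon acyl unit. The forward step is a C-acylation of a malonate, which a magnesium chelate secures.

## Other disconnections considered

Alternative 1: The cut is the C1–C6 bond alone, made in a compound that already contains rings A and B. Forward, the open-chain trienone A1, bound through its phenol and ketone oxygens to a chiral Lewis acid, would close by disrotatory 6π-electrocyclisation and tautomerise to the conjugated dienyl ketone A2, in which C6 is the only stereocentre.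
- In its favour: A1 is flat and achiral, the aryl ketone and chromene are in place before ring C exists, and no protecting groups are needed. On convergence and step economy this plan is better than the chosen one.
- Against it here: A2 lacks the prenyl group, so C2 and C1 must still be made by conjugate addition of a prenyl nucleophile to a dienone, where 1,6-addition at C4 and transfer through the wrong allyl terminus both compete, followed by protonation at C1. Lewis-acid acceleration of carbocyclic 6π closures is best established for an acceptor on C2 of the triene, not on a terminal carbon as in A1. The (4Z) geometry of A1 is prone to isomerisation, and further 1,5-hydrogen shifts could move the diene of A2 into conjugation with phenyl and erase C6.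
- Comparison: on structure, alternative 1 leaves two of three stereocentres to a later, less controlled addition, whereas the chosen plan derives C2 from C6 by a stereospecific substitution. On mechanism, both rely on one catalytic asymmetric step (equal), but the chosen one belongs to a reaction class with direct precedent. On step economy, alternative 1 is the shorter.

Alternative 2: The cuts lie in ring A: the two bonds from C1' and its silyloxy-bearing neighbour to the rest of the ring, and the bond that closes the ring at the phenol carbon. Forward, heating 3-methoxycyclobutenone A5 with siloxyalkyne A4 would give phenol A3 through 4π opening to a vinylketene, [2+2] addition to the alkyne, a second 4π opening, 6π closure and tautomerisation.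
- In its favour: the crowded ring A is made under neutral thermal conditions without a hindered aryllithium, and the regiochemistry is dictated by the polarity of the ynol ether. The two ortho oxygens emerge differentiated (one free, one silylated), so a single chromene annulation would follow from constitution and not from stoichiometry; on this point the alternative is better than the chosen plan.
- Against it here: A4 must already contain ring C with its three stereocentres, so the hard part of the molecule needs its own synthesis plus a homologation to the alkyne. After the key step, carbinol deprotection and oxidation, desilylation and annulation remain.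
- Comparison: on structure, it builds the easy ring and leaves the hard one. On mechanism, the pericyclic cascade is as predictable as the cycloaddition of the chosen plan (equal). On step economy, it is clearly longer.

Alternative 3: The cut is the C3=C4 double bond. Forward, the second-generation Hoveyda–Grubbs catalyst would load onto the terminal vinyl group of acyclic diene A7 and close onto its trisubstituted butenyl alkene with loss of propene, giving A6, which is the same compound as 12 of the chosen route. A7 would come from an Ireland–Claisen rearrangement in which one carbinol stereocentre is transferred through a chair transition state into the vicinal C1/C2 pair and is itself consumed.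
- In its favour: every step belongs to a heavily used reaction class, the ring-forming step creates no stereocentre and so cannot erode any, and the endgame from A6 is shared with the chosen plan. On predictability of the individual steps it is the equal of the chosen plan or better.
- Against it here: the prenyl group of A7 is a third alkene that the ruthenium carbene can engage, giving a seven-membered ring or cross-metathesis products. The rearrangement fixes only two of the three stereocentres, so C6 must be set beforehand and matched to the transferred chirality.
- Comparison: on structure, the chosen plan makes two ring bonds and three stereocentres in one catalytic step from an achiral diene, while alternative 3 spreads the same work over an asymmetric step, a rearrangement and a metathesis. On mechanism, alternative 3 is safer step by step but has a chemoselectivity problem the chosen plan lacks. On step economy, the way to A6 would be roughly twice as long as the way to 12.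

Key step: step 5

Remark on the chemistry (materials): (2E)-3-methoxy-2-methylprop-2-enoic acid 2, a standard reagent for building the thymine ring, is taken as a purchasable building block.

Remark on the chemistry (catalyst sense): which antipode of the bis(oxazoline) leads to 10 in step 5 is settled by a test reaction; both antipodes are articles of commerce.

## Route

Step 1
Reactants: 1 dimethyl malonate; 2 (2E)-3-methoxy-2-methylprop-2-enoic acid
Product: 4 dimethyl 2-[(2E)-3-methoxy-2-methylprop-2-enoyl]propanedioate, via (2E)-3-methoxy-2-methylprop-2-enoyl chloride 3 (not isolated)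
Conditions: (COCl)2, DMF (cat.), CH2Cl2, 0 °C → rt; concentrate; then 1, MgCl2, Et3N, MeCN, 0 °C → rt; aq. HCl work-up
Reagents that add atoms: none
Why: Oxalyl chloride with catalytic DMF turns the vinylogous carbonic acid 2 into 3 without touching the enol ether; the magnesium chelate of 1 (MgCl2/Et3N soft enolisation) is then C-acylated (Claisen-type acylation of a malonate), the acid chloride carbonyl being far more electrophilic than the β-methoxy carbon, and the product is held as its unreactive magnesium enolate until acidic work-up.

Step 2
Reactants: 4 dimethyl 2-[(2E)-3-methoxy-2-methylprop-2-enoyl]propanedioate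
Product: 5 methyl 4-hydroxy-5-methyl-2-oxo-2H-pyran-3-carboxylate
Conditions: p-TsOH·H2O (1.1 equiv), toluene, 90 °C, methanol distilled off
Reagents that add atoms: water, O
Why: One equivalent of water under acid hydrolyses the β-methoxy enone to the hydroxymethylene ketone, whose enol oxygen closes onto one of the two equivalent esters with loss of methanol (lactonisation, the same closure by which alkoxymethylene β-keto esters give 6-unsubstituted 4-hydroxy-2-pyrones). The product is a stabilised vinylogous acid, which drives the sequence, and the small amount of water limits cleavage of the tricarbonyl.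

Step 3
Reactants: 5 methyl 4-hydroxy-5-methyl-2-oxo-2H-pyran-3-carboxylate
Product: 6 methyl 5-methyl-2-oxo-4-{[(trifluoromethyl)sulfonyl]oxy}-2H-pyran-3-carboxylate
Conditions: Tf2O, Et3N, CH2Cl2, −78 → 0 °C
Reagents that add atoms: trifluoromethanesulfonic anhydride, O=S(=O)(OS(=O)(=O)C(F)(F)F)C(F)(F)F
Why: O-Sulfonylation of a vinylogous carboxylic acid: the acidic 4-hydroxy group of 5 is triflated by Tf2O and a tertiary amine at low temperature, as is routine for 4-hydroxy-2-pyrones and 4-hydroxycoumarins; 6 is used promptly because it is a vinylogous mixed anhydride.

Step 4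
Reactants: 6 methyl 5-methyl-2-oxo-4-{[(trifluoromethyl)sulfonyl]oxy}-2H-pyran-3-carboxylate; 7 tributyl(3-methylbut-2-en-1-yl)stannane
Product: 8 methyl 5-methyl-4-(3-methylbut-2-en-1-yl)-2-oxo-2H-pyran-3-carboxylate
Conditions: Pd(PPh3)4 (5 mol %), LiCl, THF, 65 °C
Reagents that add atoms: none
Why: Stille coupling: the electron-poor enol triflate adds readily to zerovalent palladium, chloride makes the palladium intermediate ready for transmetallation with 7, and reductive elimination from the allyl(pyronyl)palladium species takes place at the unsubstituted allyl terminus, giving the linear prenyl group. The neutral conditions spare the base-sensitive pyrone and its acidic side-chain CH2.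

Step 5
Reactants: 8 methyl 5-methyl-4-(3-methylbut-2-en-1-yl)-2-oxo-2H-pyran-3-carboxylate; 9 styrene
Product: 10 methyl (1R,4S,8S)-6-methyl-5-(3-methylbut-2-en-1-yl)-3-oxo-8-phenyl-2-oxabicyclo[2.2.2]oct-5-ene-4-carboxylate
Conditions: Cu(OTf)2 (15 mol %), 2,2'-(propane-2,2-diyl)bis(4-tert-butyl-4,5-dihydro-1,3-oxazole) (17 mol %, the enantiomer that delivers 10), 4 Å MS, CH2Cl2, 25 °C, 9 (5 equiv)
Reagents that add atoms: none
Why: The divalent copper centre of the Cu(OTf)2–bis(oxazoline) complex is chelated by the lactone and ester carbonyl oxygens of 8, which lowers the LUMO of the diene C1=C2–C3=C4 (ring C numbering), and 9 adds across C1 and C4 in a concerted but asynchronous [4+2] cycloaddition of inverse electron demand. The closest known reaction type is the copper bis(oxazoline)-catalysed Diels–Alder reaction of 2-pyrone-3-carboxylates with styrenes and enol ethers, which gives the same kind of bridged lactone. The one ring that is closed, carbocyclic ring C, is formed by an intermolecular suprafacial [4+2] closure that makes C4–C5 and C1–C6 and dearomatises the pyrone, whose O–C(=O) unit becomes the two-atom bridge of the bicyclo[2.2.2] frame. Regiochemistry follows from polarity: the CH2 terminus of 9, which carries the larger HOMO coefficient, bonds to C4, the most electrophilic diene terminus, so the benzylic carbon bonds to C1. C6 is set by the endo rule: the phenyl ring lies under the C2=C3 bond and away from the lactone bridge, where it gains secondary overlap with the diene and avoids the catalyst-bound carbonyl groups. C1 and C4 are fixed relative to each other and to C6 by suprafacial addition to one face of the pyrone, and that face is chosen by the ligand, one tert-butyl group of which covers the opposite face of the chelate on the lactone side, where the dienophile must sit. The step therefore needs regio-, endo- and enantioselectivity; the substrate secures the first two through its polarity and offers two-point binding through its 1,3-dicarbonyl unit, the methyl ester being the smallest ester and so the one least twisted out of the ring plane by the neighbouring prenyl group. Working at 25 °C keeps 10 well below the temperature at which such adducts extrude CO2, and molecular sieves suppress adventitious triflic acid that could attack the prenyl alkene or polymerise 9.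

Step 6
Reactants: 10 methyl (1R,4S,8S)-6-methyl-5-(3-methylbut-2-en-1-yl)-3-oxo-8-phenyl-2-oxabicyclo[2.2.2]oct-5-ene-4-carboxylate
Product: 12 methyl (1R,2S,6R)-3-methyl-2-(3-methylbut-2-en-1-yl)-6-phenylcyclohex-3-ene-1-carboxylate, via malonic half-acid 11 (not isolated)
Conditions: Pd(OAc)2 (5 mol %), n-Bu3P (10 mol %), HCO2H, Et3N, dioxane, 40 °C; then 100 °C
Reagents that add atoms: none
Why: Tsuji–Mandai formate hydrogenolysis of an allylic carboxylate: zerovalent palladium ionises the strained allylic C4–O bond with inversion, so the metal sits on the face opposite the oxygen (the phenyl face), and the σ-allyl palladium formate bound at the less hindered C4 passes hydride through a cyclic transition state to C2 on that same face, which puts prenyl trans to phenyl and the alkene at C3=C4 (the small n-Bu3P favours this regiochemistry). Warming then decarboxylates the malonic half-acid 11 (the former lactone carbonyl leaves as CO2), and the resulting ester enol is protonated at C1 anti to the pseudoaxial C2 prenyl group (kinetic protonation of an exocyclic enol from its less hindered face), giving the ester cis to prenyl and trans to phenyl, the arrangement with ester and phenyl both equatorial.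

Step 7
Reactants: 12 methyl (1R,2S,6R)-3-methyl-2-(3-methylbut-2-en-1-yl)-6-phenylcyclohex-3-ene-1-carboxylate
Product: 13 [(1R,2S,6R)-3-methyl-2-(3-methylbut-2-en-1-yl)-6-phenylcyclohex-3-en-1-yl]methanol
Conditions: LiAlH4, THF, 0 °C
Reagents that add atoms: none
Why: Hydride reduction of an ester to the primary alcohol; LiAlH4 at 0 °C does not touch the unactivated alkenes and does not enolise C1.

Step 8
Reactants: 13 [(1R,2S,6R)-3-methyl-2-(3-methylbut-2-en-1-yl)-6-phenylcyclohex-3-en-1-yl]methanol
Product: 14 (1R,2S,6R)-3-methyl-2-(3-methylbut-2-en-1-yl)-6-phenylcyclohex-3-ene-1-carbaldehyde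
Conditions: DMP, CH2Cl2, rt
Reagents that add atoms: none
Why: Dess–Martin oxidation stops at the aldehyde under nearly neutral conditions; 14 is not chromatographed but used at once, so that the α-stereocentre C1 has no opportunity to equilibrate.

Step 9
Reactants: 15 5-methoxyresorcinol
Product: 16 1-methoxy-3,5-bis(methoxymethoxy)benzene
Conditions: MOMCl, i-Pr2NEt, CH2Cl2, 0 °C → rt
Reagents that add atoms: chloromethyl methyl ether, COCCl
Why: O-Alkylation of both phenols with chloromethyl methyl ether and a hindered amine base; the methoxymethyl acetals are chosen because they direct the lithiation of step 10 and are removed by mild acid in step 12.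

Step 10
Reactants: 14 (1R,2S,6R)-3-methyl-2-(3-methylbut-2-en-1-yl)-6-phenylcyclohex-3-ene-1-carbaldehyde; 16 1-methoxy-3,5-bis(methoxymethoxy)benzene
Product: 18 [4-methoxy-2,6-bis(methoxymethoxy)phenyl][(1R,2S,6R)-3-methyl-2-(3-methylbut-2-en-1-yl)-6-phenylcyclohex-3-en-1-yl]methanol (both carbinol epimers), via aryllithium 17 (not isolated)
Conditions: 16 (1.5 equiv), n-BuLi, THF, 0 °C; then 14, −78 → 0 °C; H2O quench
Reagents that add atoms: none
Why: Directed ortho-metalation: the position between the two OMOM groups is the most acidic and doubly coordinated site of 16, so n-BuLi gives 17 regioselectively, and at −78 °C its 1,2-addition to the aldehyde outruns enolisation of C1. The new carbinol centre is formed without control, which is immaterial because it is oxidised in step 11.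

Step 11
Reactants: 18 [4-methoxy-2,6-bis(methoxymethoxy)phenyl][(1R,2S,6R)-3-methyl-2-(3-methylbut-2-en-1-yl)-6-phenylcyclohex-3-en-1-yl]methanol
Product: 19 [4-methoxy-2,6-bis(methoxymethoxy)phenyl][(1R,2S,6R)-3-methyl-2-(3-methylbut-2-en-1-yl)-6-phenylcyclohex-3-en-1-yl]methanone
Conditions: DMP, CH2Cl2, rt
Reagents that add atoms: none
Why: Dess–Martin oxidation of the hindered benzylic carbinol to the ketone; the neutral conditions keep the acetals and the alkenes, and both carbinol epimers converge on one ketone.

Step 12
Reactants: 19 [4-methoxy-2,6-bis(methoxymethoxy)phenyl][(1R,2S,6R)-3-methyl-2-(3-methylbut-2-en-1-yl)-6-phenylcyclohex-3-en-1-yl]methanone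
Product: 20 (2,6-dihydroxy-4-methoxyphenyl)[(1R,2S,6R)-3-methyl-2-(3-methylbut-2-en-1-yl)-6-phenylcyclohex-3-en-1-yl]methanone
Conditions: HCl (3 M aq.), MeOH, 45 °C
Reagents that add atoms: none
Why: Acid-catalysed acetal exchange with methanol removes both MOM groups as dimethoxymethane; dilute acid at 45 °C is mild enough for the trisubstituted alkenes, and the freed phenols are stabilised by hydrogen bonding to the ketone.

Step 13
Reactants: 20 (2,6-dihydroxy-4-methoxyphenyl)[(1R,2S,6R)-3-methyl-2-(3-methylbut-2-en-1-yl)-6-phenylcyclohex-3-en-1-yl]methanone; 21 3-methylbut-2-enal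
Product: 22 (7-hydroxy-5-methoxy-2,2-dimethyl-2H-chromen-8-yl)[(1R,2S,6R)-3-methyl-2-(3-methylbut-2-en-1-yl)-6-phenylcyclohex-3-en-1-yl]methanone
Conditions: 21 (1.1 equiv), ethylenediammonium diacetate (10 mol %), toluene, 110 °C
Reagents that add atoms: none
Why: Chromene annulation: the ammonium acetate catalyst condenses 21 at the nucleophilic ring A carbon ortho to a phenol (Knoevenagel-type), loss of water gives an ortho-quinone methide, and oxa-6π electrocyclisation closes ring B. The two ortho sites of 20 are equivalent, so one regioisomer results, and one equivalent of 21 together with the lower reactivity of the remaining chelated phenol keeps the reaction at mono-annulation; no stereocentre is touched.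

## Compound list

1 | dimethyl malonate | COC(=O)CC(=O)OC | starting material
2 | (2E)-3-methoxy-2-methylprop-2-enoic acid | CO/C=C(\C)C(=O)O | starting material
3 | (2E)-3-methoxy-2-methylprop-2-enoyl chloride | CO/C=C(\C)C(=O)Cl | intermediate (not isolated)
4 | dimethyl 2-[(2E)-3-methoxy-2-methylprop-2-enoyl]propanedioate | CO/C=C(\C)C(=O)C(C(=O)OC)C(=O)OC | intermediate
5 | methyl 4-hydroxy-5-methyl-2-oxo-2H-pyran-3-carboxylate | COC(=O)C1=C(O)C(C)=COC1=O | intermediate
6 | methyl 5-methyl-2-oxo-4-{[(trifluoromethyl)sulfonyl]oxy}-2H-pyran-3-carboxylate | COC(=O)C1=C(OS(=O)(=O)C(F)(F)F)C(C)=COC1=O | intermediate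
7 | tributyl(3-methylbut-2-en-1-yl)stannane | CCCC[Sn](CCCC)(CCCC)CC=C(C)C | starting material
8 | methyl 5-methyl-4-(3-methylbut-2-en-1-yl)-2-oxo-2H-pyran-3-carboxylate | COC(=O)C1=C(CC=C(C)C)C(C)=COC1=O | intermediate
9 | styrene | C=Cc1ccccc1 | starting material
10 | methyl (1R,4S,8S)-6-methyl-5-(3-methylbut-2-en-1-yl)-3-oxo-8-phenyl-2-oxabicyclo[2.2.2]oct-5-ene-4-carboxylate | O=C1O[C@@H]2C[C@@H](c3ccccc3)[C@@]1(C(=O)OC)C(CC=C(C)C)=C2C | intermediate
11 | (1S,2R,6S)-1-(methoxycarbonyl)-3-methyl-2-(3-methylbut-2-en-1-yl)-6-phenylcyclohex-3-ene-1-carboxylic acid | OC(=O)[C@]1(C(=O)OC)[C@H](CC=C(C)C)C(C)=CC[C@H]1c1ccccc1 | intermediate (not isolated)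
12 | methyl (1R,2S,6R)-3-methyl-2-(3-methylbut-2-en-1-yl)-6-phenylcyclohex-3-ene-1-carboxylate | COC(=O)[C@@H]1[C@H](CC=C(C)C)C(C)=CC[C@H]1c1ccccc1 | intermediate
13 | [(1R,2S,6R)-3-methyl-2-(3-methylbut-2-en-1-yl)-6-phenylcyclohex-3-en-1-yl]methanol | OC[C@@H]1[C@H](CC=C(C)C)C(C)=CC[C@H]1c1ccccc1 | intermediate
14 | (1R,2S,6R)-3-methyl-2-(3-methylbut-2-en-1-yl)-6-phenylcyclohex-3-ene-1-carbaldehyde | O=C[C@@H]1[C@H](CC=C(C)C)C(C)=CC[C@H]1c1ccccc1 | intermediate
15 | 5-methoxyresorcinol (5-methoxybenzene-1,3-diol) | COc1cc(O)cc(O)c1 | starting material
16 | 1-methoxy-3,5-bis(methoxymethoxy)benzene | COCOc1cc(OC)cc(OCOC)c1 | intermediate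
17 | [4-methoxy-2,6-bis(methoxymethoxy)phenyl]lithium | [Li]c1c(OCOC)cc(OC)cc1OCOC | intermediate (not isolated)
18 | [4-methoxy-2,6-bis(methoxymethoxy)phenyl][(1R,2S,6R)-3-methyl-2-(3-methylbut-2-en-1-yl)-6-phenylcyclohex-3-en-1-yl]methanol (both carbinol epimers) | COCOc1cc(OC)cc(OCOC)c1C(O)[C@@H]1[C@H](CC=C(C)C)C(C)=CC[C@H]1c1ccccc1 | intermediate
19 | [4-methoxy-2,6-bis(methoxymethoxy)phenyl][(1R,2S,6R)-3-methyl-2-(3-methylbut-2-en-1-yl)-6-phenylcyclohex-3-en-1-yl]methanone | COCOc1cc(OC)cc(OCOC)c1C(=O)[C@@H]1[C@H](CC=C(C)C)C(C)=CC[C@H]1c1ccccc1 | intermediate
20 | (2,6-dihydroxy-4-methoxyphenyl)[(1R,2S,6R)-3-methyl-2-(3-methylbut-2-en-1-yl)-6-phenylcyclohex-3-en-1-yl]methanone | COc1cc(O)c(C(=O)[C@@H]2[C@H](CC=C(C)C)C(C)=CC[C@H]2c2ccccc2)c(O)c1 | intermediate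
21 | 3-methylbut-2-enal | CC(C)=CC=O | starting material
22 | (7-hydroxy-5-methoxy-2,2-dimethyl-2H-chromen-8-yl)[(1R,2S,6R)-3-methyl-2-(3-methylbut-2-en-1-yl)-6-phenylcyclohex-3-en-1-yl]methanone | COc1cc(O)c(C(=O)[C@@H]2[C@H](CC=C(C)C)C(C)=CC[C@H]2c2ccccc2)c2c1C=CC(C)(C)O2 | target

## Step count and least certain steps

Total: 13 steps. Longest linear sequence: 12 steps (steps 1–8 and 10–13, from 2 to 22); step 9 is a one-step side branch.

Step 5 (key step). The most likely failure is a sluggish cycloaddition: the 4,5-dialkyl pyrone is a weaker diene than the usual substrates, and the prenyl group next to the ester twists it out of the ring plane and weakens chelation. Acid-induced cyclisation of the prenyl group onto a carbonyl oxygen, or cationic oligomerisation of 9, could then overtake the [4+2] reaction. Poor facial discrimination is the second possibility. Fallback (sets out from 8 and 9, returns at 11): run the cycloaddition without a chiral catalyst under high pressure (about 12 kbar, CH2Cl2, 25 °C), which should give the racemic endo adduct rac-methyl (1R,4S,8S)-6-methyl-5-(3-methylbut-2-en-1-yl)-3-oxo-8-phenyl-2-oxabicyclo[2.2.2]oct-5-ene-4-carboxylate F1. Opening under the palladium/formate conditions of step 6 at 40 °C should give the racemic half-acid rac-(1S,2R,6S)-1-(methoxycarbonyl)-3-methyl-2-(3-methylbut-2-en-1-yl)-6-phenylcyclohex-3-ene-1-carboxylic acid F2. This, the only carboxylic acid of the route, is resolved by crystallisation of its salt with 1-phenylethylamine of the required handedness, 1-phenylethanaminium (1S,2R,6S)-1-(methoxycarbonyl)-3-methyl-2-(3-methylbut-2-en-1-yl)-6-phenylcyclohex-3-ene-1-carboxylate F3 (the amine enantiomer used is that for which the salt of 11 is the less soluble one). Acidification returns 11, which is heated as in the second stage of step 6.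

Step 6. The most likely failure is slow ionisation, because the palladium must approach the face of the C2=C3 bond under which the endo phenyl group lies. Thermal loss of CO2 from 10, β-hydride elimination or loss of CO2 from the π-allyl intermediate to a diene, or hydride delivery to C4 could then compete. Protonation of C1 from the wrong face would lower the diastereomeric purity; this is met by regenerating the ester enolate with LDA at −78 °C and quenching with a hindered phenol. Fallback (sets out from 10, returns at 12): NaOMe in methanol at 0 °C opens the lactone by acyl–oxygen cleavage to dimethyl (4R,6S)-4-hydroxy-3-methyl-2-(3-methylbut-2-en-1-yl)-6-phenylcyclohex-2-ene-1,1-dicarboxylate F4. A Mitsunobu reaction with 2-nitrobenzenesulfonohydrazide (PPh3, diethyl azodicarboxylate, −30 °C, then rt) inverts C4, and the allylic diazene so formed loses N2 by a suprafacial retro-ene shift that delivers hydrogen to C2 on the phenyl face, giving dimethyl (2R,6S)-3-methyl-2-(3-methylbut-2-en-1-yl)-6-phenylcyclohex-3-ene-1,1-dicarboxylate F5. Krapcho dealkoxycarbonylation (LiCl, wet DMSO, 150 °C) then gives 12, with C1 set by the same kind of protonation as in step 6.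

Step 4. The most likely failure is transfer of the allyl unit through its substituted terminus (giving the 1,1-dimethylallyl isomer), or exchange of triflate for chloride before oxidative addition. Fallback (sets out from 6, returns at 8): Stille coupling with allyltributylstannane, which has no such ambiguity, to methyl 5-methyl-2-oxo-4-(prop-2-en-1-yl)-2H-pyran-3-carboxylate F6, then cross-metathesis with an excess of 2-methylbut-2-ene under the second-generation Grubbs catalyst (CH2Cl2, 40 °C) to install the two terminal methyl groups.

Step 2. The most likely failure is acid-induced cleavage of the tricarbonyl (loss of the acyl group, or of an ester with decarboxylation) running faster than lactonisation. Fallback (sets out from 1, returns at 5): C-acylate 1 with propanoyl chloride (MgCl2, Et3N, MeCN) to dimethyl 2-propanoylpropanedioate F7. Form its dianion (NaH, then LDA, THF, −78 °C) and formylate the terminal carbanion with ethyl formate to dimethyl 2-(2-methyl-3-oxopropanoyl)propanedioate F8, whose hydroxymethylene form should lactonise to 5 on acidification, so that no enol ether has to be hydrolysed under forcing acid.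

Step 13. The most likely failure is a second annulation at the remaining phenol, or slow condensation because both phenols are tied up in hydrogen bonds to the ketone. Fallback (sets out from 20, returns at 22): mono-O-alkylation of 20 with 3-chloro-3-methylbut-1-yne (K2CO3, KI, acetone, 55 °C) to {2-hydroxy-4-methoxy-6-[(2-methylbut-3-yn-2-yl)oxy]phenyl}[(1R,2S,6R)-3-methyl-2-(3-methylbut-2-en-1-yl)-6-phenylcyclohex-3-en-1-yl]methanone F9, then heating in N,N-diethylaniline at 140 °C. Propargyl Claisen rearrangement to the only free ortho carbon, 1,5-hydrogen shift and oxa-6π closure should give 22.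

## Further compounds

F1 | step 5 | rac-methyl (1R,4S,8S)-6-methyl-5-(3-methylbut-2-en-1-yl)-3-oxo-8-phenyl-2-oxabicyclo[2.2.2]oct-5-ene-4-carboxylate (racemate, one enantiomer drawn) | O=C1O[C@@H]2C[C@@H](c3ccccc3)[C@@]1(C(=O)OC)C(CC=C(C)C)=C2C
F2 | step 5 | rac-(1S,2R,6S)-1-(methoxycarbonyl)-3-methyl-2-(3-methylbut-2-en-1-yl)-6-phenylcyclohex-3-ene-1-carboxylic acid (racemate, one enantiomer drawn) | OC(=O)[C@]1(C(=O)OC)[C@H](CC=C(C)C)C(C)=CC[C@H]1c1ccccc1
F3 | step 5 | 1-phenylethanaminium (1S,2R,6S)-1-(methoxycarbonyl)-3-methyl-2-(3-methylbut-2-en-1-yl)-6-phenylcyclohex-3-ene-1-carboxylate (the amine, a single enantiomer, is drawn without its configuration) | CC([NH3+])c1ccccc1.[O-]C(=O)[C@]1(C(=O)OC)[C@H](CC=C(C)C)C(C)=CC[C@H]1c1ccccc1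
F4 | step 6 | dimethyl (4R,6S)-4-hydroxy-3-methyl-2-(3-methylbut-2-en-1-yl)-6-phenylcyclohex-2-ene-1,1-dicarboxylate | COC(=O)C1(C(=O)OC)C(CC=C(C)C)=C(C)[C@H](O)C[C@H]1c1ccccc1
F5 | step 6 | dimethyl (2R,6S)-3-methyl-2-(3-methylbut-2-en-1-yl)-6-phenylcyclohex-3-ene-1,1-dicarboxylate | COC(=O)C1(C(=O)OC)[C@H](CC=C(C)C)C(C)=CC[C@H]1c1ccccc1
F6 | step 4 | methyl 5-methyl-2-oxo-4-(prop-2-en-1-yl)-2H-pyran-3-carboxylate | COC(=O)C1=C(CC=C)C(C)=COC1=O
F7 | step 2 | dimethyl 2-propanoylpropanedioate | CCC(=O)C(C(=O)OC)C(=O)OC
F8 | step 2 | dimethyl 2-(2-methyl-3-oxopropanoyl)propanedioate | O=CC(C)C(=O)C(C(=O)OC)C(=O)OC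
F9 | step 13 | {2-hydroxy-4-methoxy-6-[(2-methylbut-3-yn-2-yl)oxy]phenyl}[(1R,2S,6R)-3-methyl-2-(3-methylbut-2-en-1-yl)-6-phenylcyclohex-3-en-1-yl]methanone | COc1cc(O)c(C(=O)[C@@H]2[C@H](CC=C(C)C)C(C)=CC[C@H]2c2ccccc2)c(OC(C)(C)C#C)c1
A1 | alternative 1 | (2E,4Z,6E)-1-(7-hydroxy-5-methoxy-2,2-dimethyl-2H-chromen-8-yl)-4-methyl-7-phenylhepta-2,4,6-trien-1-one | COc1cc(O)c(C(=O)/C=C/C(C)=C\C=C\c2ccccc2)c2c1C=CC(C)(C)O2
A2 | alternative 1 | (7-hydroxy-5-methoxy-2,2-dimethyl-2H-chromen-8-yl)[(6S)-3-methyl-6-phenylcyclohexa-1,3-dien-1-yl]methanone | COc1cc(O)c(C(=O)C2=CC(C)=CC[C@H]2c2ccccc2)c2c1C=CC(C)(C)O2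
A3 | alternative 2 | 2-{(R)-(tert-butyldimethylsilyloxy)[(1R,2S,6R)-3-methyl-2-(3-methylbut-2-en-1-yl)-6-phenylcyclohex-3-en-1-yl]methyl}-5-methoxy-3-(triisopropylsilyloxy)phenol | COc1cc(O)c([C@H](O[Si](C)(C)C(C)(C)C)[C@@H]2[C@H](CC=C(C)C)C(C)=CC[C@H]2c2ccccc2)c(O[Si](C(C)C)(C(C)C)C(C)C)c1
A4 | alternative 2 | tert-butyldimethyl{[(1R)-1-[(1R,2S,6R)-3-methyl-2-(3-methylbut-2-en-1-yl)-6-phenylcyclohex-3-en-1-yl]-3-(triisopropylsilyloxy)prop-2-yn-1-yl]oxy}silane | CC(C)[Si](C(C)C)(C(C)C)OC#C[C@H](O[Si](C)(C)C(C)(C)C)[C@@H]1[C@H](CC=C(C)C)C(C)=CC[C@H]1c1ccccc1
A5 | alternative 2 | 3-methoxycyclobut-2-en-1-one | COC1=CC(=O)C1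
A6 | alternative 3 | methyl (1R,2S,6R)-3-methyl-2-(3-methylbut-2-en-1-yl)-6-phenylcyclohex-3-ene-1-carboxylate (same structure as 12) | COC(=O)[C@@H]1[C@H](CC=C(C)C)C(C)=CC[C@H]1c1ccccc1
A7 | alternative 3 | methyl (2R,3S)-3-[(2E)-but-2-en-2-yl]-6-methyl-2-[(1R)-1-phenylbut-3-en-1-yl]hept-5-enoate | COC(=O)[C@H]([C@H](CC=C(C)C)/C(C)=C/C)[C@@H](CC=C)c1ccccc1
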